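**Strategy.** The six-membered carbocycle holds a β-hydroxy ketone (C2 carbonyl, C3 methylene, C4 carbinol) next to quaternary C1, and is disconnected at C3–C4. In the forward direction the keto-aldehyde 4-C-acetyl-2-O-benzoyl-3-O-benzyl-L-xylose, stored as its pyranose, undergoes an amine-catalysed intramolecular aldol addition. This forms the C3–C4 bond, closes the cyclohexanone ring and sets the C4 carbinol in one operation. Because C1 carries no hydrogen, only the methyl group can act as the nucleophile. The precursor takes C5 and C6 unchanged from D-arabinose; C1 is created by axial ethynylation of a pyranosid-4-ulose, and the alkyne is then hydrated to the acetyl group.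

Key step: step 10

Remark on numbering: ring locants are C1 (quaternary carbinol bearing C7), C2 (ketone), C3 (CH2), C4 (OH), C5 (OBz), C6 (OH). Pyranose intermediates carry sugar locants; sugar C1, C2, C3, C4 and C5 become ring C4, C5, C6, C1 and C7.

Assumption: ketone 12 reacts from the 1C4 chair, in which the allyloxy group is axial and O2 and O3 are equatorial.

**Step 1**
Reactants: 1 D-arabinose; 2 allyl alcohol
Product: 3 allyl β-D-arabinopyranoside
Conditions: allyl alcohol (solvent), HCl (cat.), 70 °C; crystallisation
Reagents that add atoms: allyl alcohol C=CCO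
Why: Fischer glycosidation under thermodynamic control should converge on the pyranoside with the axial (β-D) allyloxy group, which crystallises, and it leaves the C2–C4 stereocentres of D-arabinose untouched.

**Step 2**
Reactants: 3 allyl β-D-arabinopyranoside; 4 2,2-dimethoxypropane
Product: 5 allyl 3,4-O-isopropylidene-β-D-arabinopyranoside
Conditions: Me2C(OMe)2, TsOH (cat.), acetone, rt
Reagents that add atoms: 2,2-dimethoxypropane COC(C)(C)OC
Why: Acid-catalysed transacetalisation (acetonide formation) should bridge only the cis-3,4-diol (O3 equatorial, O4 axial) as a dioxolane and leave the O2 hydroxyl free.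

**Step 3**
Reactants: 5 allyl 3,4-O-isopropylidene-β-D-arabinopyranoside; 6 benzoyl chloride
Product: 7 allyl 2-O-benzoyl-3,4-O-isopropylidene-β-D-arabinopyranoside
Conditions: BzCl, pyridine, DMAP (cat.), CH2Cl2, 0 °C to rt
Reagents that add atoms: benzoyl chloride O=C(Cl)c1ccccc1
Why: Pyridine-mediated acylation of the only free hydroxyl installs the ester that ends as the C5 benzoate of the target.

**Step 4**
Reactants: 7 allyl 2-O-benzoyl-3,4-O-isopropylidene-β-D-arabinopyranoside
Product: 8 allyl 2-O-benzoyl-β-D-arabinopyranoside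
Conditions: AcOH–H2O (4:1), 50 °C
Reagents that add atoms: none
Why: Mild acid hydrolysis of the dioxolane acetal should free the 3,4-diol while the allyl glycoside and the benzoate persist.

**Step 5**
Reactants: 8 allyl 2-O-benzoyl-β-D-arabinopyranoside; 9 benzyl bromide
Product: 11 allyl 2-O-benzoyl-3-O-benzyl-β-D-arabinopyranoside, via stannylene acetal 10 (not isolated)
Conditions: Bu2SnO, toluene, reflux (Dean–Stark); then BnBr, Bu4NBr (cat.), 80 °C
Reagents that add atoms: benzyl bromide BrCc1ccccc1; dibutyltin oxide CCCC[Sn](=O)CCCC (its tin is present only in intermediate 10)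
Why: In stannylene-acetal-mediated alkylation of a cis-diol the equatorial oxygen is the reactive one, so benzylation should take place at O3 and leave the axial O4 hydroxyl free for oxidation.

**Step 6**
Reactants: 11 allyl 2-O-benzoyl-3-O-benzyl-β-D-arabinopyranoside
Product: 12 allyl 2-O-benzoyl-3-O-benzyl-β-D-threo-pentopyranosid-4-ulose
Conditions: Dess–Martin periodinane, CH2Cl2, rt
Reagents that add atoms: none
Why: Dess–Martin oxidation of the remaining secondary alcohol proceeds without base, which should prevent β-elimination of the C2 benzoate and epimerisation at C3.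

**Step 7**
Reactants: 12 allyl 2-O-benzoyl-3-O-benzyl-β-D-threo-pentopyranosid-4-ulose; 13 ethynylmagnesium bromide
Product: 14 allyl 2-O-benzoyl-3-O-benzyl-4-C-ethynyl-α-L-xylopyranoside
Conditions: HC≡CMgBr, CeCl3, THF, −78 °C; then 12, −78 °C; aq. NH4Cl
Reagents that add atoms: ethynylmagnesium bromide C#C[Mg]Br
Why: Addition of a weakly basic organocerium acetylide to the ketone should follow the axial trajectory of the 1C4 chair, on the face opposite the axial allyloxy group where only the C2 axial hydrogen is syn-axial to the small rod-shaped nucleophile, so the ethynyl group becomes axial and the new tertiary hydroxyl equatorial (L-xylo, the future C1), while the low basicity spares the benzoate and avoids enolisation toward C3.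

**Step 8**
Reactants: 14 allyl 2-O-benzoyl-3-O-benzyl-4-C-ethynyl-α-L-xylopyranoside; 15 water
Product: 16 allyl 4-C-acetyl-2-O-benzoyl-3-O-benzyl-α-L-xylopyranoside
Conditions: Ph3PAuNTf2 (cat.), H2O, MeOH, rt to 40 °C
Reagents that add atoms: water O
Why: Gold-catalysed Markovnikov hydration of the terminal alkyne gives the methyl ketone, and since the cationic gold catalyst activates alkynes in preference to alkenes the allyl group, the esters and the tertiary alcohol should be unaffected.

**Step 9**
Reactants: 16 allyl 4-C-acetyl-2-O-benzoyl-3-O-benzyl-α-L-xylopyranoside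
Product: 18 4-C-acetyl-2-O-benzoyl-3-O-benzyl-L-xylopyranose (anomeric mixture), via prop-1-enyl glycoside 17 (not isolated)
Conditions: [Ir(cod)(PMePh2)2]PF6 (cat., H2-activated), THF, rt; then 0.1 M HCl, acetone–H2O, 40 °C
Reagents that add atoms: none
Why: Iridium-hydride-catalysed isomerisation of the allyl ether to the enol ether, followed by mild acid hydrolysis of that enol ether (anomeric deallylation), should free the hemiacetal without touching benzoate, benzyl ether or ketone.

**Step 10**
Reactants: 18 4-C-acetyl-2-O-benzoyl-3-O-benzyl-L-xylopyranose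
Product: 20 (1S,4R,5R,6S)-6-benzyloxy-1,4-dihydroxy-1-(hydroxymethyl)-2-oxocyclohexan-5-yl benzoate (ring locants as above), via aldehydo form 19 (not isolated)
Conditions: proline (30 mol%, enantiomer giving the (4R)-aldol), DMSO (0.05 M), rt
Reagents that add atoms: none
Why: The pyranose opens by ring–chain tautomerism to aldehydo form 19, proline condenses with the methyl ketone to an enamine at the methyl carbon (quaternary C1 offers no other enolisable position), and this enamine adds to the aldehyde carbon to form the C3–C4 bond before hydrolysis returns the catalyst. The closest known reaction type is the amine-mediated intramolecular aldol cyclisation of 6-deoxyhexos-5-uloses, the carbon–carbon bond-forming stage of the Ferrier carbocyclisation. The cyclohexanone ring closes in the 6-(enolendo)-exo-trig mode. The only new stereocentre, C4, should be set by a chair-like transition state in which the C5 benzoate, the C6 benzyl ether and C7 are equatorial and the aldehyde oxygen is axial, gauche to the enamine carbon and within reach of the proline carboxylic acid; this places the C4 hydroxyl cis to O5 and trans to O6 (4R). The step needs enolisation at the methyl ketone and not at the aldehyde, and must avoid loss of the C6 benzyloxy group and benzoyl migration: the aldehyde is α-branched, α-acyloxylated and largely masked as the hemiacetal, so it is a poor enamine donor, and the near-neutral medium disfavours E1cB elimination, acyl shifts and dehydration of the aldol.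

**Step 11**
Reactants: 20 the aldol product of step 10; 6 benzoyl chloride
Product: 21 [(1S,4R,5R,6S)-5-benzoyloxy-6-benzyloxy-1,4-dihydroxy-2-oxocyclohexyl]methyl benzoate
Conditions: BzCl (1.1 equiv), 2,4,6-collidine, CH2Cl2, −40 to 0 °C
Reagents that add atoms: benzoyl chloride O=C(Cl)c1ccccc1
Why: Kinetically controlled acylation with a hindered pyridine base (regioselective benzoylation) should pick the primary C7 hydroxyl over the axial secondary C4 hydroxyl and the tertiary C1 hydroxyl.

**Step 12**
Reactants: 21 the C7 benzoate of step 11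
Product: 22 [(1S,4R,5R,6S)-5-benzoyloxy-1,4,6-trihydroxy-2-oxocyclohexyl]methyl benzoate (CNP0127041.1)
Conditions: H2 (1 atm), Pd(OH)2/C, EtOAc, rt
Reagents that add atoms: none
Why: Catalytic hydrogenolysis of the benzyl ether in a neutral aprotic solvent should release the C6 hydroxyl without reducing the ketone, cleaving the benzoates or touching any stereocentre.

**Compound list**

1 | D-arabinose | O=C[C@@H](O)[C@H](O)[C@H](O)CO | starting material
2 | allyl alcohol | C=CCO | starting material
3 | allyl β-D-arabinopyranoside | C=CCO[C@@H]1OC[C@@H](O)[C@@H](O)[C@@H]1O | intermediate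
4 | 2,2-dimethoxypropane | COC(C)(C)OC | starting material
5 | allyl 3,4-O-isopropylidene-β-D-arabinopyranoside | C=CCO[C@@H]1OC[C@H]2OC(C)(C)O[C@H]2[C@@H]1O | intermediate
6 | benzoyl chloride | O=C(Cl)c1ccccc1 | starting material
7 | allyl 2-O-benzoyl-3,4-O-isopropylidene-β-D-arabinopyranoside | C=CCO[C@@H]1OC[C@H]2OC(C)(C)O[C@H]2[C@@H]1OC(=O)c1ccccc1 | intermediate
8 | allyl 2-O-benzoyl-β-D-arabinopyranoside | C=CCO[C@@H]1OC[C@@H](O)[C@@H](O)[C@@H]1OC(=O)c1ccccc1 | intermediate
9 | benzyl bromide | BrCc1ccccc1 | starting material
10 | allyl 2-O-benzoyl-3,4-O-dibutylstannylene-β-D-arabinopyranoside (stannylene acetal) | C=CCO[C@@H]1OC[C@H]2O[Sn](CCCC)(CCCC)O[C@H]2[C@@H]1OC(=O)c1ccccc1 | intermediate (not isolated)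
11 | allyl 2-O-benzoyl-3-O-benzyl-β-D-arabinopyranoside | C=CCO[C@@H]1OC[C@@H](O)[C@@H](OCc2ccccc2)[C@@H]1OC(=O)c1ccccc1 | intermediate
12 | allyl 2-O-benzoyl-3-O-benzyl-β-D-threo-pentopyranosid-4-ulose | C=CCO[C@@H]1OCC(=O)[C@@H](OCc2ccccc2)[C@@H]1OC(=O)c1ccccc1 | intermediate
13 | ethynylmagnesium bromide | C#C[Mg]Br | starting material
14 | allyl 2-O-benzoyl-3-O-benzyl-4-C-ethynyl-α-L-xylopyranoside | C=CCO[C@@H]1OC[C@@](O)(C#C)[C@@H](OCc2ccccc2)[C@@H]1OC(=O)c1ccccc1 | intermediate
15 | water | O | starting material
16 | allyl 4-C-acetyl-2-O-benzoyl-3-O-benzyl-α-L-xylopyranoside | C=CCO[C@@H]1OC[C@@](O)(C(C)=O)[C@@H](OCc2ccccc2)[C@@H]1OC(=O)c1ccccc1 | intermediate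
17 | prop-1-enyl 4-C-acetyl-2-O-benzoyl-3-O-benzyl-α-L-xylopyranoside (E/Z) | CC=CO[C@@H]1OC[C@@](O)(C(C)=O)[C@@H](OCc2ccccc2)[C@@H]1OC(=O)c1ccccc1 | intermediate (not isolated)
18 | 4-C-acetyl-2-O-benzoyl-3-O-benzyl-L-xylopyranose (anomeric mixture) | OC1OC[C@@](O)(C(C)=O)[C@@H](OCc2ccccc2)[C@@H]1OC(=O)c1ccccc1 | intermediate
19 | 4-C-acetyl-2-O-benzoyl-3-O-benzyl-aldehydo-L-xylose | O=C[C@@H](OC(=O)c1ccccc1)[C@H](OCc1ccccc1)[C@@](O)(CO)C(C)=O | intermediate (not isolated)
20 | (1S,4R,5R,6S)-6-benzyloxy-1,4-dihydroxy-1-(hydroxymethyl)-2-oxocyclohexan-5-yl benzoate | OC[C@@]1(O)C(=O)C[C@@H](O)[C@@H](OC(=O)c2ccccc2)[C@@H]1OCc1ccccc1 | intermediate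
21 | [(1S,4R,5R,6S)-5-benzoyloxy-6-benzyloxy-1,4-dihydroxy-2-oxocyclohexyl]methyl benzoate | O=C(OC[C@@]1(O)C(=O)C[C@@H](O)[C@@H](OC(=O)c2ccccc2)[C@@H]1OCc1ccccc1)c1ccccc1 | intermediate
22 | [(1S,4R,5R,6S)-5-benzoyloxy-1,4,6-trihydroxy-2-oxocyclohexyl]methyl benzoate (CNP0127041.1) | O=C(OC[C@@]1(O)C(=O)C[C@@H](O)[C@@H](OC(=O)c2ccccc2)[C@@H]1O)c1ccccc1 | target

**Totals**

Total step count: 12. Longest linear sequence: 12 steps (D-arabinose to 22).

**Steps most likely to fail**

Step 10. The amine may engage the aldehyde instead of the methyl ketone, with loss of benzyl alcohol by β-elimination or epimerisation at C5. The benzoate may migrate, or the aldol may dehydrate or revert. The fallback generates the enolate reductively and regiospecifically. It sets out from 16, which is brominated at the methyl group with pyrrolidone hydrotribromide in THF (a reagent that brominates enolisable ketones in preference to alkenes) to give allyl 2-O-benzoyl-3-O-benzyl-4-C-(bromoacetyl)-α-L-xylopyranoside F3. Anomeric deallylation as in step 9 gives 2-O-benzoyl-3-O-benzyl-4-C-(bromoacetyl)-L-xylopyranose F4. Indium powder in THF–H2O should then form the metal enolate only at the brominated carbon and close the ring by an intramolecular Reformatsky-type addition to the lactol aldehyde. A metal-bridged chair places the aldehyde oxygen axial as before, and the route is rejoined at 20.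

Step 7. The acetylide may attack from the equatorial direction and give the 4-epimeric tertiary alcohol (poor facial selectivity). The fallback delivers oxygen, not carbon, to the ring carbon with a bulky reagent. It sets out from 12, which undergoes Wittig ethylidenation (Ph3P=CHCH3, THF, −78 to 0 °C) to give allyl 2-O-benzoyl-3-O-benzyl-4-deoxy-4-C-ethylidene-β-D-threo-pentopyranoside F1. Dihydroxylation with OsO4 (cat.) and NMO in acetone–H2O should attack the exocyclic alkene from the equatorial side, so the tertiary hydroxyl becomes equatorial. The trisubstituted alkene should react ahead of the allyl ether, and the reaction is stopped after one equivalent of oxidant. This gives allyl 2-O-benzoyl-3-O-benzyl-4-C-(1-hydroxyethyl)-α-L-xylopyranoside F2. Dess–Martin oxidation of its secondary alcohol returns to the route at 16, bypassing step 8.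

Step 11. Acylation may fail to discriminate between the C7 and C4 hydroxyls, or the base may trigger dehydration or loss of formaldehyde from the β-hydroxy ketone. The fallback installs the C7 ester before the ring is closed. It sets out from 18, which is opened with EtSH and BF3·OEt2 in CH2Cl2 at −20 °C to give 4-C-acetyl-2-O-benzoyl-3-O-benzyl-L-xylose diethyl dithioacetal F5. Benzoylation (BzCl, pyridine, 0 °C), where only a primary and a tertiary hydroxyl compete, gives 4-C-acetyl-2,5-di-O-benzoyl-3-O-benzyl-L-xylose diethyl dithioacetal F6. Unmasking with I2 and NaHCO3 in aqueous acetone gives 4-C-acetyl-2,5-di-O-benzoyl-3-O-benzyl-aldehydo-L-xylose F7. This is cyclised under the conditions of step 10 and returns to the route at 21.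

**Further compounds**

F1 | step 7 | allyl 2-O-benzoyl-3-O-benzyl-4-deoxy-4-C-ethylidene-β-D-threo-pentopyranoside (E/Z) | C=CCO[C@@H]1OCC(=CC)[C@@H](OCc2ccccc2)[C@@H]1OC(=O)c1ccccc1
F2 | step 7 | allyl 2-O-benzoyl-3-O-benzyl-4-C-(1-hydroxyethyl)-α-L-xylopyranoside (carbinol epimers) | C=CCO[C@@H]1OC[C@@](O)(C(C)O)[C@@H](OCc2ccccc2)[C@@H]1OC(=O)c1ccccc1
F3 | step 10 | allyl 2-O-benzoyl-3-O-benzyl-4-C-(bromoacetyl)-α-L-xylopyranoside | C=CCO[C@@H]1OC[C@@](O)(C(=O)CBr)[C@@H](OCc2ccccc2)[C@@H]1OC(=O)c1ccccc1
F4 | step 10 | 2-O-benzoyl-3-O-benzyl-4-C-(bromoacetyl)-L-xylopyranose (anomeric mixture) | OC1OC[C@@](O)(C(=O)CBr)[C@@H](OCc2ccccc2)[C@@H]1OC(=O)c1ccccc1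
F5 | step 11 | 4-C-acetyl-2-O-benzoyl-3-O-benzyl-L-xylose diethyl dithioacetal | CCSC(SCC)[C@@H](OC(=O)c1ccccc1)[C@H](OCc1ccccc1)[C@@](O)(CO)C(C)=O
F6 | step 11 | 4-C-acetyl-2,5-di-O-benzoyl-3-O-benzyl-L-xylose diethyl dithioacetal | CCSC(SCC)[C@@H](OC(=O)c1ccccc1)[C@H](OCc1ccccc1)[C@@](O)(COC(=O)c1ccccc1)C(C)=O
F7 | step 11 | 4-C-acetyl-2,5-di-O-benzoyl-3-O-benzyl-aldehydo-L-xylose | O=C[C@@H](OC(=O)c1ccccc1)[C@H](OCc1ccccc1)[C@@](O)(COC(=O)c1ccccc1)C(C)=O
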